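## Structural features

The target is a coumarin whose benzo ring (ring A) is fully substituted: methyl groups on C6 and C8, a free phenol on C7, the lactone oxygen on C8a, a (2S)-2-hydroxypropyl chain on C5 and the C4 methine on C4a. C3 of the pyranone ring (ring B) is joined by one sp2–sp2 bond to C6' of ring C, a (2R)-2-methyl-2,3-dihydro-4H-pyran-4-one, so ring C hangs from the oxygen-bearing end of its vinylogous ester. The two stereocentres, the side-chain carbinol (S) and C2' of ring C (R), are eight bonds apart and have no stereogenic neighbours, so there is no relative stereocontrol to exert and each is best bought in a small chiral building block. Fragile groups are the vinylogous ester of ring C (β-elimination opens it and would cost the C2' configuration), the lactone and its C3=C4 bond (nucleophiles, hydride, hydrogenation), the phenol between two methyl groups (oxidants) and the carbinol, which lies within reach of C4. The real difficulty is the pattern of ring A: C5 is meta to both oxygen atoms, so neither electrophilic substitution nor directed metalation can place the chiral chain there, and its neighbours C4a and C6 must also carry carbon. The key step uses the contiguous triad C5, C4a, C8a: with iodine on C4a, the C8a oxygen as the single blocking ortho group and a free C–H on C5, a palladium–norbornene relay attaches the chain to C5 and the C4 carbon to C4a in one operation. The chain oxygen then holds C4 in a temporary isochroman ring.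

## Logic of the disconnections

**24 to 22 (through 23).** The O1'–C6' bond of ring C is cut (reverse of a 6-endo-dig oxa-Michael addition) and the three hydroxyl groups are capped with silicon. A vinylogous ester is safest made last, from an ynone whose hydroxyl carbon already has the right configuration. Ring C becomes an open chain with one bought stereocentre. The forward step must remove three silyl groups and close the ring under acid without reopening ring C.

**22 to 16 + 20 (through 21).** The ketone is taken back to a carbinol and the C3–C(sp) bond is cut. An sp2–sp coupling at an electron-poor alkenyl-type bromide is the most dependable way to put carbon on C3 of the lactone. The gain is convergence, with the chain arriving in three steps of its own. The demand is that the oxidant of the forward sequence meets only one free hydroxyl group, which is why silyl ethers are in place.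

**20 to 17 (through 19 and 18).** The C2–C3 bond of the hexynol is cut (acetylide plus aldehyde), and the aldehyde is traced to the ester. The (R) centre is bought with 17 and never becomes a reacting centre. The new carbinol carbon needs no control because it is oxidized later. The β-silyloxy aldehyde must be handled without elimination.

**16 to 13 (through 14).** The C3–Br bond and the two O–Si bonds are cut. Ring A has no free position, so an electrophile can only enter at C3. The hydroxyl groups must be masked before bromine is used.

**13 to 10 (through 12 and 11).** The lactone O1–C2 bond is cut, the C3=C4 bond is traded for a C4–O bond to the side-chain oxygen, and both phenols are capped as MOM ethers. This is where the temporary isochroman pays off: C4 is still sp3 when the lactone closes, so the geometry problem of an ortho-hydroxycinnamate does not arise. One ester now stands for phenol, lactone, alkene and free carbinol. The forward step must break the benzylic C4–O bond and not the C–O bond of the stereocentre.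

**10 to 8 (through 9).** The C6–CH3 bond (coumarin numbering) is cut to C–Br and then to C–H. The carbon next to the reacting ortho position must carry only hydrogen during the key step. The forward cross-coupling has to work at a bromide with two ortho substituents without destroying the β-alkoxy ester.

**8 to 4 + 5 + 6 (through 7).** The C4–O bond (oxa-Michael), the C4a–C4 bond (Heck) and the C5–CH2 bond (ortho alkylation) are cut, giving three components. This is the only cut that reaches the meta-to-oxygen carbon C5 directly. It returns a two-step arene and two bulk chemicals, one of which carries the stereocentre. The demand is one free and unhindered ortho C–H, one blocked ortho position and protecting groups that tolerate base.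

**4 to 1 (through 3 and 2).** The C–I bond and the two O–CH2 bonds are cut. The MOM group directs metalation to the carbon that becomes C4a. The forward step needs ring lithiation to win over deprotonation of the methyl group.

## Other disconnections considered

Alternative 1: Ring C is traced to the 3,5-disubstituted isoxazole A4, which is cut across C4'–C5' into the 3-ethynylcoumarin A1 and the nitrile oxide A3. A3 would be generated in the flask from oxime A2 (from 19) by chlorination and loss of HCl.
- Forward key step: the (3+2) cycloaddition would join the nitrile oxide carbon (future C4') to the terminal alkyne carbon (C5') and place the ring oxygen on C6'. Reductive N–O cleavage (for example Mo(CO)6 in wet acetonitrile) would unveil a β-amino enone, and acid would hydrolyse it, remove the silyl groups and close ring C.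
- In its favour: terminal alkynes and nitrile oxides combine with dependable regiochemistry, the union needs no metal, and the 1,3-dioxygenated chain travels as a stable aromatic ring. On robustness of the intermediate it is the better plan, since the chosen route passes through the electrophilic ynone 22, and it avoids an oxidation step.
- Against it: A1 needs two steps from 16 (coupling with trimethylsilylacetylene, desilylation), the N–O cleavage must spare the coumarin C3=C4 bond and the lactone, and A3 can dimerize.
- Comparison: structurally both plans put an sp carbon on C3 and both take the (R) centre from 17, so they are equal in stereochemical security. Mechanistically the alternative replaces one conjugate addition by a cycloaddition, a reduction and a hydrolysis. It would need about five operations from 16 to 24 where the chosen plan needs three. It concerns ring C only and is compatible with the Catellani construction, so it competes with steps 12–14 and not with step 3.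

Alternative 2: The C5–CH2 and C6–CH3 bonds are cut together. Bromoarene A5 would give the aryne A6 with lithium 2,2,6,6-tetramethylpiperidide.
- Forward key step: allylmagnesium bromide should add at the aryne carbon remote from the methoxy group (future C5), and the aryl–metal species left at C6 would be quenched with iodomethane to give A7.
- In its favour: the chain carbon on C5 and the C6 methyl group are set in one step with regiochemistry fixed by the neighbouring methoxy group. Here the alternative is better than the chosen plan, which spends steps 4 and 5 on the C6 methyl group. Its key step also needs no transition metal.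
- Against it: A7 is achiral. The (S)-carbinol would have to be made by Wacker oxidation and enantioselective reduction of a benzyl methyl ketone, a class for which high selectivity is not assured, whereas the chosen plan buys the centre with 5. C4a still lacks its carbon, the methyl ethers need a harsh cleavage early on, and the aryl–magnesium intermediate may react sluggishly with iodomethane.
- Comparison: the aryne route is strongly basic and polar, with low tolerance for functional groups, where the palladium relay runs under carbonate base. It would need about eight steps to reach the stage of 13 against six. One further point where it is equal or better: the salicylaldehyde it passes through would allow a Knoevenagel condensation with a β-keto ester that already carries the ring C chain, forming ring B and the C3–C6' bond together.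

Alternative 3: Ring A is cut at C8a–C8, C6–C7 and C4a–C8a. The components are the diazo ketone A8 and the siloxyalkyne A9.
- Forward key step: irradiation of A8 would cause a Wolff rearrangement to the vinylketene A10. A (2+2) cycloaddition with A9, four-electron ring opening, six-electron electrocyclization and tautomerization would then give phenol A11.
- In its favour: all six positions of ring A are placed at once with full regiocontrol, including both methyl groups. The two ring oxygens emerge differentiated (free phenol for C8a, silyl ether for C7), which is better than the chosen plan, where both are unveiled in step 6 and one must be masked again in step 7. The stereocentre is again bought.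
- Against it: A8 is itself a multistep target (an α'-diazo enone from diazo transfer to the ethyl ketone), A9 must be made by ynolate chemistry, and the photochemical step is less convenient on scale. A11 still lacks the C4 carbon, so ortho-formylation and an olefination–lactonization must follow.
- Comparison: the pericyclic cascade needs no catalyst and builds a ring, whereas the palladium relay decorates an existing ring with two bonds. It would need roughly ten to eleven steps to reach the stage of 13 against six. As in Alternative 2, its salicylaldehyde stage would permit a Knoevenagel route to the C3 substituent, which is a point in its favour.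

Key step: step 3

Assumption: the C1 epimers of the isochromans 8 to 12 are carried on as mixtures because step 6 turns this carbon into sp2 C4; 5 is volatile and is used in excess in a closed vessel.

## Route

Step 1
Reactants: 1 2-methylresorcinol (2-methylbenzene-1,3-diol)
Product: 2 1,3-bis(methoxymethoxy)-2-methylbenzene
Conditions: NaH, MOMCl, THF–DMF, 0 °C → rt
Reagents that add atoms: chloromethyl methyl ether (MOMCl), COCCl
Why: Double Williamson etherification of the two phenoxides. MOM ethers direct the lithiation of step 2, are inert to the basic palladium steps 3 and 5 and leave together in the acid of step 6.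

Step 2
Reactants: 2 1,3-bis(methoxymethoxy)-2-methylbenzene
Product: 4 1-iodo-2,4-bis(methoxymethoxy)-3-methylbenzene, via aryllithium 3 (not isolated)
Conditions: n-BuLi, TMEDA, THF, 0 °C; then I2, −78 °C → rt
Reagents that add atoms: iodine, II
Why: Directed ortho-metalation: the OMOM group steers n-BuLi to C4 (C6 is equivalent), and iodine quenches the aryllithium. Ring lithiation next to OMOM should outrun deprotonation of the methyl group, and one equivalent of base limits double functionalization.

Step 3
Reactants: 4 1-iodo-2,4-bis(methoxymethoxy)-3-methylbenzene; 5 (S)-propylene oxide [(2S)-2-methyloxirane]; 6 methyl acrylate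
Product: 8 methyl 2-[(1RS,3S)-6,8-bis(methoxymethoxy)-3,7-dimethyl-3,4-dihydro-1H-isochromen-1-yl]acetate, via hydroxy cinnamate 7 (not isolated)
Conditions: Pd(OAc)2 (10 mol %), XPhos (20 mol %), potassium 5-norbornene-2-carboxylate (50 mol %), K2CO3, NMP, 70 °C, closed vessel; then DBU (cat.), rt
Reagents that add atoms: none
Why: Catellani reaction (palladium–norbornene cooperative catalysis) with an epoxide as ortho-alkylating agent, Heck termination and oxa-Michael addition; this three-component isochroman synthesis is known for ortho-substituted aryl iodides and is applied here to a more electron-rich one. Zerovalent palladium inserts into the C–I bond of 4, the norbornene inserts, and carboxylate-assisted palladation of the only free ortho C–H gives the five-membered aryl–norbornyl palladacycle of divalent palladium. The palladacycle opens 5 at its CH2 carbon in an SN2-type oxidative addition, so the stereocentre is not a reacting centre and stays (S); reductive elimination then forms the aryl–CH2 bond. With both ortho positions substituted (OMOM and the new chain), strain drives β-carbon elimination of the norbornene, and the aryl–palladium species at the former iodide carbon undergoes a Mizoroki–Heck reaction with 6 to give the (E)-cinnamate 7. The side-chain alkoxide adds to the cinnamate β-carbon in a 6-exo-trig oxa-Michael closure, which forms the isochroman ring of 8. The new C1 centre is under weak thermodynamic 1,3-control by the C3 methyl group (the cis isomer should prevail through reversible addition), but its configuration is irrelevant because step 6 turns C1 into sp2 C4. Site selectivity rests on the substrate: the iodide has exactly one ortho C–H, with only hydrogen on the adjacent meta carbon, and one blocking ortho group. The step needs Heck termination to beat C–O reductive elimination at the ipso carbon (which would give a dihydrobenzofuran) and norbornene insertion to beat direct Heck reaction of the first aryl–palladium species; an excess of 6 with a bulky biaryl phosphine serves the former and the carboxylate-bearing norbornene the latter.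

Step 4
Reactants: 8 methyl 2-[(1RS,3S)-6,8-bis(methoxymethoxy)-3,7-dimethyl-3,4-dihydro-1H-isochromen-1-yl]acetate
Product: 9 methyl 2-[(1RS,3S)-5-bromo-6,8-bis(methoxymethoxy)-3,7-dimethyl-3,4-dihydro-1H-isochromen-1-yl]acetate
Conditions: NBS, MeCN, 0 °C → rt, dark
Reagents that add atoms: N-bromosuccinimide, O=C1CCC(=O)N1Br
Why: Electrophilic aromatic bromination at the only ring C–H left, which is ortho and para to the two OMOM groups. The neutral succinimide by-product leaves the acetals intact, and the polar solvent in the dark suppresses benzylic radical bromination.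

Step 5
Reactants: 9 methyl 2-[(1RS,3S)-5-bromo-6,8-bis(methoxymethoxy)-3,7-dimethyl-3,4-dihydro-1H-isochromen-1-yl]acetate
Product: 10 methyl 2-[(1RS,3S)-6,8-bis(methoxymethoxy)-3,5,7-trimethyl-3,4-dihydro-1H-isochromen-1-yl]acetate
Conditions: MeB(OH)2, Pd(OAc)2, SPhos, K3PO4, toluene–H2O (10:1), 90 °C
Reagents that add atoms: methylboronic acid, CB(O)O
Why: Suzuki–Miyaura methylation; a dialkylbiarylphosphine is used because the bromide is electron-rich and has two ortho substituents. Partial base-induced opening of the isochroman should not be fatal, since the open cinnamate can reclose under the acid of step 6.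

Step 6
Reactants: 10 methyl 2-[(1RS,3S)-6,8-bis(methoxymethoxy)-3,5,7-trimethyl-3,4-dihydro-1H-isochromen-1-yl]acetate
Product: 13 7-hydroxy-5-[(2S)-2-hydroxypropyl]-6,8-dimethyl-2H-chromen-2-one, via diphenol ester 11 (not isolated), via tricyclic lactone 12 (not isolated)
Conditions: TsOH·H2O, MeOH, 60 °C; then toluene, 100 °C
Reagents that add atoms: none
Why: Acid-catalysed acetal cleavage of both MOM ethers gives 11, whose C8 phenol lactonizes onto the neighbouring ester to give 12. Ionization of the benzylic C4–O bond (cation stabilized by the para phenol) and loss of the C3 proton, a β-elimination, then give the coumarin. The isochroman oxygen is released as the side-chain alcohol without any bond to the stereocentre being broken, and both C4 epimers converge.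

Step 7
Reactants: 13 7-hydroxy-5-[(2S)-2-hydroxypropyl]-6,8-dimethyl-2H-chromen-2-one
Product: 14 7-[(tert-butyldimethylsilyl)oxy]-5-[(2S)-2-[(tert-butyldimethylsilyl)oxy]propyl]-6,8-dimethyl-2H-chromen-2-one
Conditions: TBSOTf, 2,6-lutidine, CH2Cl2, 0 °C → rt
Reagents that add atoms: tert-butyldimethylsilyl trifluoromethanesulfonate, CC(C)(C)[Si](C)(C)OS(=O)(=O)C(F)(F)F
Why: Silylation of the phenol and the secondary alcohol; the triflate is reactive enough for the phenol flanked by two methyl groups. The silyl ethers shield both hydroxyl groups from bromine and from the oxidant of step 13 and leave together in step 14.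

Step 8
Reactants: 14 7-[(tert-butyldimethylsilyl)oxy]-5-[(2S)-2-[(tert-butyldimethylsilyl)oxy]propyl]-6,8-dimethyl-2H-chromen-2-one
Product: 16 3-bromo-7-[(tert-butyldimethylsilyl)oxy]-5-[(2S)-2-[(tert-butyldimethylsilyl)oxy]propyl]-6,8-dimethyl-2H-chromen-2-one, via trans-3,4-dibromide 15 (not isolated)
Conditions: Br2, CH2Cl2, 0 °C; then Et3N, 0 °C → rt
Reagents that add atoms: bromine, BrBr
Why: Bromine addition across the C3=C4 bond followed by E1cB loss of HBr (C3–H is α to the lactone carbonyl, the C4 bromide is benzylic) gives the 3-bromocoumarin. Ring A has no free position, so substitution there cannot compete.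

Step 9
Reactants: 17 methyl (R)-3-hydroxybutanoate
Product: 18 methyl (3R)-3-[(tert-butyldimethylsilyl)oxy]butanoate
Conditions: TBSCl, imidazole, DMF, rt
Reagents that add atoms: tert-butyldimethylsilyl chloride, CC(C)(C)[Si](C)(C)Cl
Why: Standard silylation of a secondary alcohol; the stereocentre is not touched.

Step 10
Reactants: 18 methyl (3R)-3-[(tert-butyldimethylsilyl)oxy]butanoate
Product: 19 (3R)-3-[(tert-butyldimethylsilyl)oxy]butanal
Conditions: i-Bu2AlH, CH2Cl2, −78 °C
Reagents that add atoms: none
Why: Partial reduction of the ester through the tetrahedral aluminium hemiacetal, which is stable at low temperature and releases the aldehyde on work-up. The β-silyloxy aldehyde is used at once to avoid elimination.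

Step 11
Reactants: 19 (3R)-3-[(tert-butyldimethylsilyl)oxy]butanal
Product: 20 (3RS,5R)-5-[(tert-butyldimethylsilyl)oxy]hex-1-yn-3-ol
Conditions: ethynylmagnesium bromide, THF, −78 → 0 °C
Reagents that add atoms: ethynylmagnesium bromide, C#C[Mg]Br
Why: 1,2-Addition of the alkynyl Grignard reagent to the aldehyde. The new carbinol centre forms without control, which does not matter because step 13 oxidizes it.

Step 12
Reactants: 16 3-bromo-7-[(tert-butyldimethylsilyl)oxy]-5-[(2S)-2-[(tert-butyldimethylsilyl)oxy]propyl]-6,8-dimethyl-2H-chromen-2-one; 20 (3RS,5R)-5-[(tert-butyldimethylsilyl)oxy]hex-1-yn-3-ol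
Product: 21 7-[(tert-butyldimethylsilyl)oxy]-3-[(3RS,5R)-5-[(tert-butyldimethylsilyl)oxy]-3-hydroxyhex-1-yn-1-yl]-5-[(2S)-2-[(tert-butyldimethylsilyl)oxy]propyl]-6,8-dimethyl-2H-chromen-2-one
Conditions: Pd(PPh3)2Cl2, CuI, Et3N, THF, rt → 45 °C
Reagents that add atoms: none
Why: Sonogashira coupling; the 3-bromocoumarin is an electron-poor alkenyl-type bromide that should undergo oxidative addition readily, and the free propargylic alcohol is tolerated.

Step 13
Reactants: 21 7-[(tert-butyldimethylsilyl)oxy]-3-[(3RS,5R)-5-[(tert-butyldimethylsilyl)oxy]-3-hydroxyhex-1-yn-1-yl]-5-[(2S)-2-[(tert-butyldimethylsilyl)oxy]propyl]-6,8-dimethyl-2H-chromen-2-one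
Product: 22 7-[(tert-butyldimethylsilyl)oxy]-3-[(5R)-5-[(tert-butyldimethylsilyl)oxy]-3-oxohex-1-yn-1-yl]-5-[(2S)-2-[(tert-butyldimethylsilyl)oxy]propyl]-6,8-dimethyl-2H-chromen-2-one
Conditions: Dess–Martin periodinane, CH2Cl2, 0 °C → rt
Reagents that add atoms: none
Why: Dess–Martin oxidation of the propargylic alcohol, the only free hydroxyl group, to the ynone under near-neutral conditions that spare silyl ethers and coumarin; both carbinol epimers converge.

Step 14
Reactants: 22 7-[(tert-butyldimethylsilyl)oxy]-3-[(5R)-5-[(tert-butyldimethylsilyl)oxy]-3-oxohex-1-yn-1-yl]-5-[(2S)-2-[(tert-butyldimethylsilyl)oxy]propyl]-6,8-dimethyl-2H-chromen-2-one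
Product: 24 7-hydroxy-5-[(2S)-2-hydroxypropyl]-6,8-dimethyl-3-[(2R)-2-methyl-4-oxo-3,4-dihydro-2H-pyran-6-yl]-2H-chromen-2-one, via trihydroxy ynone 23 (not isolated)
Conditions: HF (48 % aq.), MeCN, 0 °C → rt; then TsOH·H2O (cat.), rt
Reagents that add atoms: none
Why: Cleavage of the three silyl ethers gives 23, whose C5 hydroxyl adds to the ynone β-carbon (the alkyne carbon on coumarin C3) in an acid-promoted 6-endo-dig oxa-Michael cyclization to the 2,3-dihydro-4H-pyran-4-one. C2' is the untouched carbinol carbon of 17 and therefore stays (R); the side-chain carbinol stays (S).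

## Compound list

1 | 2-methylresorcinol (2-methylbenzene-1,3-diol) | Cc1c(O)cccc1O | starting material
2 | 1,3-bis(methoxymethoxy)-2-methylbenzene | COCOc1cccc(OCOC)c1C | intermediate
3 | [2,4-bis(methoxymethoxy)-3-methylphenyl]lithium | COCOc1ccc([Li])c(OCOC)c1C | intermediate (not isolated)
4 | 1-iodo-2,4-bis(methoxymethoxy)-3-methylbenzene | COCOc1ccc(I)c(OCOC)c1C | intermediate
5 | (S)-propylene oxide [(2S)-2-methyloxirane] | C[C@H]1CO1 | starting material
6 | methyl acrylate | COC(=O)C=C | starting material
7 | methyl (2E)-3-{6-[(2S)-2-hydroxypropyl]-2,4-bis(methoxymethoxy)-3-methylphenyl}prop-2-enoate | COC(=O)/C=C/c1c(C[C@H](C)O)cc(OCOC)c(C)c1OCOC | intermediate (not isolated)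
8 | methyl 2-[(1RS,3S)-6,8-bis(methoxymethoxy)-3,7-dimethyl-3,4-dihydro-1H-isochromen-1-yl]acetate | COC(=O)CC1O[C@@H](C)Cc2cc(OCOC)c(C)c(OCOC)c21 | intermediate
9 | methyl 2-[(1RS,3S)-5-bromo-6,8-bis(methoxymethoxy)-3,7-dimethyl-3,4-dihydro-1H-isochromen-1-yl]acetate | COC(=O)CC1O[C@@H](C)Cc2c(Br)c(OCOC)c(C)c(OCOC)c21 | intermediate
10 | methyl 2-[(1RS,3S)-6,8-bis(methoxymethoxy)-3,5,7-trimethyl-3,4-dihydro-1H-isochromen-1-yl]acetate | COC(=O)CC1O[C@@H](C)Cc2c(C)c(OCOC)c(C)c(OCOC)c21 | intermediate
11 | methyl 2-[(1RS,3S)-6,8-dihydroxy-3,5,7-trimethyl-3,4-dihydro-1H-isochromen-1-yl]acetate | COC(=O)CC1O[C@@H](C)Cc2c(C)c(O)c(C)c(O)c21 | intermediate (not isolated)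
12 | tricyclic lactone: 7-hydroxy-6,8-dimethyl-3,4-dihydro-2H-chromen-2-one whose C4 is joined through oxygen to the (S)-CH(CH3)–CH2 chain on C5 (isochroman ring intact; both C4 epimers) | O=C1CC2O[C@@H](C)Cc3c(C)c(O)c(C)c(O1)c32 | intermediate (not isolated)
13 | 7-hydroxy-5-[(2S)-2-hydroxypropyl]-6,8-dimethyl-2H-chromen-2-one | Cc1c(O)c(C)c2oc(=O)ccc2c1C[C@H](C)O | intermediate
14 | 7-[(tert-butyldimethylsilyl)oxy]-5-[(2S)-2-[(tert-butyldimethylsilyl)oxy]propyl]-6,8-dimethyl-2H-chromen-2-one | Cc1c(O[Si](C)(C)C(C)(C)C)c(C)c2oc(=O)ccc2c1C[C@H](C)O[Si](C)(C)C(C)(C)C | intermediate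
15 | trans-3,4-dibromo-3,4-dihydro derivative of 14 (mixture of diastereomers) | Cc1c(O[Si](C)(C)C(C)(C)C)c(C)c2OC(=O)C(Br)C(Br)c2c1C[C@H](C)O[Si](C)(C)C(C)(C)C | intermediate (not isolated)
16 | 3-bromo-7-[(tert-butyldimethylsilyl)oxy]-5-[(2S)-2-[(tert-butyldimethylsilyl)oxy]propyl]-6,8-dimethyl-2H-chromen-2-one | Cc1c(O[Si](C)(C)C(C)(C)C)c(C)c2oc(=O)c(Br)cc2c1C[C@H](C)O[Si](C)(C)C(C)(C)C | intermediate
17 | methyl (R)-3-hydroxybutanoate | C[C@@H](O)CC(=O)OC | starting material
18 | methyl (3R)-3-[(tert-butyldimethylsilyl)oxy]butanoate | C[C@@H](O[Si](C)(C)C(C)(C)C)CC(=O)OC | intermediate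
19 | (3R)-3-[(tert-butyldimethylsilyl)oxy]butanal | C[C@@H](O[Si](C)(C)C(C)(C)C)CC=O | intermediate
20 | (3RS,5R)-5-[(tert-butyldimethylsilyl)oxy]hex-1-yn-3-ol | C#CC(O)C[C@@H](C)O[Si](C)(C)C(C)(C)C | intermediate
21 | 7-[(tert-butyldimethylsilyl)oxy]-3-[(3RS,5R)-5-[(tert-butyldimethylsilyl)oxy]-3-hydroxyhex-1-yn-1-yl]-5-[(2S)-2-[(tert-butyldimethylsilyl)oxy]propyl]-6,8-dimethyl-2H-chromen-2-one | Cc1c(O[Si](C)(C)C(C)(C)C)c(C)c2oc(=O)c(C#CC(O)C[C@@H](C)O[Si](C)(C)C(C)(C)C)cc2c1C[C@H](C)O[Si](C)(C)C(C)(C)C | intermediate
22 | 7-[(tert-butyldimethylsilyl)oxy]-3-[(5R)-5-[(tert-butyldimethylsilyl)oxy]-3-oxohex-1-yn-1-yl]-5-[(2S)-2-[(tert-butyldimethylsilyl)oxy]propyl]-6,8-dimethyl-2H-chromen-2-one | Cc1c(O[Si](C)(C)C(C)(C)C)c(C)c2oc(=O)c(C#CC(=O)C[C@@H](C)O[Si](C)(C)C(C)(C)C)cc2c1C[C@H](C)O[Si](C)(C)C(C)(C)C | intermediate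
23 | 7-hydroxy-3-[(5R)-5-hydroxy-3-oxohex-1-yn-1-yl]-5-[(2S)-2-hydroxypropyl]-6,8-dimethyl-2H-chromen-2-one | Cc1c(O)c(C)c2oc(=O)c(C#CC(=O)C[C@@H](C)O)cc2c1C[C@H](C)O | intermediate (not isolated)
24 | 7-hydroxy-5-[(2S)-2-hydroxypropyl]-6,8-dimethyl-3-[(2R)-2-methyl-4-oxo-3,4-dihydro-2H-pyran-6-yl]-2H-chromen-2-one | Cc1c(O)c(C)c2oc(=O)c(C3=CC(=O)C[C@@H](C)O3)cc2c1C[C@H](C)O | target

## Step count and least certain steps

Total step count: 14. Longest linear sequence: 11 steps (steps 1–8 and 12–14); steps 9–11 make the side fragment.

**Step 3 (key step).** Three processes are the most likely to go wrong: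
- The first aryl–palladium species may react with 6 before the norbornene inserts, which would give a plain Heck product without the side chain.
- The alkoxide may close onto the ipso carbon by C–O reductive elimination faster than 6 inserts, which would give dihydrobenzofuran formation.
- 5 may be lost by evaporation or by iodide opening, and the electron-rich ring slows oxidative addition.

The fallback builds the same bonds stepwise, without the norbornene relay, setting out from 2 and coming back at 8:
- Sterically governed C–H borylation ([Ir(OMe)(cod)]2, 4,4'-di-tert-butyl-2,2'-bipyridine, B2pin2) at the only ring C–H without an ortho neighbour would give the boronate 2-[3,5-bis(methoxymethoxy)-4-methylphenyl]-4,4,5,5-tetramethyl-1,3,2-dioxaborolane F1.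
- Iododeboronation (NaI, TsN(Cl)Na, aqueous THF) would give 5-iodo-1,3-bis(methoxymethoxy)-2-methylbenzene F2.
- Iodine–magnesium exchange (i-PrMgCl·LiCl) and CuI-catalysed opening of 5 at its CH2 carbon would give (2S)-1-[3,5-bis(methoxymethoxy)-4-methylphenyl]propan-2-ol F3.
- Directed ortho-lithiation (n-BuLi, TMEDA, two equivalents) with a DMF quench would give 6-[(2S)-2-hydroxypropyl]-2,4-bis(methoxymethoxy)-3-methylbenzaldehyde F4, in equilibrium with its lactol.
- A Wittig reaction with methyl (triphenylphosphoranylidene)acetate would give 7, which closes to 8 with a trace of DBU.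

This costs five steps in place of two.

**Step 6.** The benzylic C–O bond may ionize before the lactone has closed, which would deliver the (E)-cinnamate whose ester cannot reach the phenol. Methanolysis of the lactone is possible if the solvent switch is incomplete, and the carbinol may dehydrate on long heating. The fallback separates the events and uses light for the alkene geometry. From 10, MOM cleavage with HCl in MeOH at rt gives 11, and DBU would then open the isochroman by E1cB to methyl (2E)-3-{2,4-dihydroxy-6-[(2S)-2-hydroxypropyl]-3,5-dimethylphenyl}prop-2-enoate F5. Irradiation at 365 nm (E to Z isomerization) is followed by spontaneous lactonization, and the route is rejoined at 13.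

**Step 14.** The aryl silyl ether shielded by two methyl groups may cleave incompletely. Water or fluoride may add to the ynone intermolecularly. β-Elimination in ring C (opening to a dienone and reclosure) would erode the C2' configuration. The fallback closes ring C by addition–elimination instead of alkyne hydroalkoxylation. From 22, conjugate addition of Et2NH (EtOH, rt) would give the β-amino enone 7-[(tert-butyldimethylsilyl)oxy]-3-[(5R)-5-[(tert-butyldimethylsilyl)oxy]-1-(diethylamino)-3-oxohex-1-en-1-yl]-5-[(2S)-2-[(tert-butyldimethylsilyl)oxy]propyl]-6,8-dimethyl-2H-chromen-2-one F6. Aqueous HF in MeCN would then remove the silyl groups, and the freed C5 hydroxyl would displace the amine at the vinylogous amide to give 24.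

**Step 5.** Oxidative addition and transmetalation may be slow at the doubly ortho-substituted, electron-rich bromide, leading to protodebromination. The aqueous phosphate may hydrolyse the ester or open the isochroman. The fallback changes the order so that the methyl group enters at the coumarin stage. From 9, the acid cascade of step 6 would give 6-bromo-7-hydroxy-5-[(2S)-2-hydroxypropyl]-8-methyl-2H-chromen-2-one F7. Silylation as in step 7 would give 6-bromo-7-[(tert-butyldimethylsilyl)oxy]-5-[(2S)-2-[(tert-butyldimethylsilyl)oxy]propyl]-8-methyl-2H-chromen-2-one F8. A base-free Negishi methylation (MeZnCl, Pd(OAc)2, SPhos, THF, 50 °C) would then give 14.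

**Step 2.** Deprotonation of the methyl group between the two OMOM groups, double lithiation or over-iodination may occur. The fallback uses electrophilic substitution first. From 1, mono-iodination (I2, NaHCO3, aqueous THF, 0 °C) at C4 would give 4-iodo-2-methylbenzene-1,3-diol F9, and the double etherification of step 1 would then give 4.

## Further compounds

F1 | step 3 | 2-[3,5-bis(methoxymethoxy)-4-methylphenyl]-4,4,5,5-tetramethyl-1,3,2-dioxaborolane | COCOc1cc(B2OC(C)(C)C(C)(C)O2)cc(OCOC)c1C
F2 | step 3 | 5-iodo-1,3-bis(methoxymethoxy)-2-methylbenzene | COCOc1cc(I)cc(OCOC)c1C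
F3 | step 3 | (2S)-1-[3,5-bis(methoxymethoxy)-4-methylphenyl]propan-2-ol | COCOc1cc(C[C@H](C)O)cc(OCOC)c1C
F4 | step 3 | 6-[(2S)-2-hydroxypropyl]-2,4-bis(methoxymethoxy)-3-methylbenzaldehyde | COCOc1cc(C[C@H](C)O)c(C=O)c(OCOC)c1C
F5 | step 6 | methyl (2E)-3-{2,4-dihydroxy-6-[(2S)-2-hydroxypropyl]-3,5-dimethylphenyl}prop-2-enoate | COC(=O)/C=C/c1c(C[C@H](C)O)c(C)c(O)c(C)c1O
F6 | step 14 | 7-[(tert-butyldimethylsilyl)oxy]-3-[(5R)-5-[(tert-butyldimethylsilyl)oxy]-1-(diethylamino)-3-oxohex-1-en-1-yl]-5-[(2S)-2-[(tert-butyldimethylsilyl)oxy]propyl]-6,8-dimethyl-2H-chromen-2-one | Cc1c(O[Si](C)(C)C(C)(C)C)c(C)c2oc(=O)c(C(=CC(=O)C[C@@H](C)O[Si](C)(C)C(C)(C)C)N(CC)CC)cc2c1C[C@H](C)O[Si](C)(C)C(C)(C)C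
F7 | step 5 | 6-bromo-7-hydroxy-5-[(2S)-2-hydroxypropyl]-8-methyl-2H-chromen-2-one | Cc1c(O)c(Br)c(C[C@H](C)O)c2ccc(=O)oc12
F8 | step 5 | 6-bromo-7-[(tert-butyldimethylsilyl)oxy]-5-[(2S)-2-[(tert-butyldimethylsilyl)oxy]propyl]-8-methyl-2H-chromen-2-one | Cc1c(O[Si](C)(C)C(C)(C)C)c(Br)c(C[C@H](C)O[Si](C)(C)C(C)(C)C)c2ccc(=O)oc12
F9 | step 2 | 4-iodo-2-methylbenzene-1,3-diol | Cc1c(O)ccc(I)c1O
A1 | alternative 1 | 7-[(tert-butyldimethylsilyl)oxy]-5-[(2S)-2-[(tert-butyldimethylsilyl)oxy]propyl]-3-ethynyl-6,8-dimethyl-2H-chromen-2-one | Cc1c(O[Si](C)(C)C(C)(C)C)c(C)c2oc(=O)c(C#C)cc2c1C[C@H](C)O[Si](C)(C)C(C)(C)C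
A2 | alternative 1 | (3R)-3-[(tert-butyldimethylsilyl)oxy]butanal oxime | C[C@@H](O[Si](C)(C)C(C)(C)C)CC=NO
A3 | alternative 1 | (3R)-3-[(tert-butyldimethylsilyl)oxy]butanenitrile oxide | C[C@@H](O[Si](C)(C)C(C)(C)C)CC#[N+][O-]
A4 | alternative 1 | 7-[(tert-butyldimethylsilyl)oxy]-5-[(2S)-2-[(tert-butyldimethylsilyl)oxy]propyl]-3-{3-[(2R)-2-[(tert-butyldimethylsilyl)oxy]propyl]-1,2-oxazol-5-yl}-6,8-dimethyl-2H-chromen-2-one | Cc1c(O[Si](C)(C)C(C)(C)C)c(C)c2oc(=O)c(-c3cc(C[C@@H](C)O[Si](C)(C)C(C)(C)C)no3)cc2c1C[C@H](C)O[Si](C)(C)C(C)(C)C
A5 | alternative 2 | 1-bromo-2,4-dimethoxy-3-methylbenzene | COc1ccc(Br)c(OC)c1C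
A6 | alternative 2 | 3,5-dimethoxy-4-methylbenzyne (1,2-didehydro-3,5-dimethoxy-4-methylbenzene) | COC1=CC#CC(OC)=C1C
A7 | alternative 2 | 1,3-dimethoxy-2,4-dimethyl-5-(prop-2-en-1-yl)benzene | C=CCc1cc(OC)c(C)c(OC)c1C
A8 | alternative 3 | (6S)-2-diazo-4-methylidene-6-[(triisopropylsilyl)oxy]heptan-3-one | CC(=[N+]=[N-])C(=O)C(=C)C[C@H](C)O[Si](C(C)C)(C(C)C)C(C)C
A9 | alternative 3 | triisopropyl(prop-1-yn-1-yloxy)silane | CC#CO[Si](C(C)C)(C(C)C)C(C)C
A10 | alternative 3 | (5S)-2-methyl-3-methylidene-5-[(triisopropylsilyl)oxy]hex-1-en-1-one (vinylketene) | CC(=C=O)C(=C)C[C@H](C)O[Si](C(C)C)(C(C)C)C(C)C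
A11 | alternative 3 | 2,4-dimethyl-3-[(triisopropylsilyl)oxy]-5-[(2S)-2-[(triisopropylsilyl)oxy]propyl]phenol | Cc1c(O)cc(C[C@H](C)O[Si](C(C)C)(C(C)C)C(C)C)c(C)c1O[Si](C(C)C)(C(C)C)C(C)C
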